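**Plan**

- Retrosynthesis: the C15 methylene and the C6 carbinol go back to an anhydride carbonyl and a ketone; the C20–O bond of the 19,20-lactone goes back to a C20–N lactam bond; the C9–O–C13 ether goes back to a 9α-hydroxy butenolide and then to the 3-substituted furan; the N–C20 bond goes back to a C19 acyl azide; the C19 acid goes back to the 19,6β-lactone of marrubiin.
- Forward: rings A and B arrive intact with marrubiin. The bridged δ-lactam ring (N, C19, C4, C5, C10, C20) closes first, then the furan is oxidised and the oxolane ring (O, C9, C11, C12, C13) closes at C13, then nitrogen is exchanged for oxygen in the bridge, and the γ-lactone is finished last.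
- Enabling feature: on ring A the carbonyl carbon C19 (axial on C4) and the methyl carbon C20 (axial on C10) are syn-diaxial on the β face, so a nitrogen atom carried by C19 lies next to a C20–H bond. C6, the other carbon within reach, is held as a ketone.
- Stereochemistry: C4, C5, C8, C9 and C10 are those of marrubiin; C6 is set by hydride attack on the α face of the ketone; C13 (S) is set in a reversible oxa-Michael closure, with separation and recycling of the epimer.

Key step: step 5

Remark: marrubiin (1) is taken as a purchasable natural product; labdane numbering is used, and "x,y-olide" or "x,y-lactam" means carbonyl at C-x and heteroatom on C-y.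
Remark: keto acid 6 is drawn open; as a γ-keto acid it may rest as its cyclic hydroxy-lactone tautomer, which reopens as the carboxylate under the basic conditions of step 4.

**Step 1**
Reactants: 1 marrubiin; 2 allyl bromide
Product: 4 allyl marrubiinate, via potassium marrubiinate 3 (not isolated)
Conditions: KOH (1.1 equiv), EtOH/H2O, reflux; evaporate; then 2, DMF, 0 °C → rt
Reagents that add atoms: potassium hydroxide, [K+].[OH-]
Why: Saponification opens the 19,6β-lactone and the resulting carboxylate is O-alkylated by allyl bromide in an SN2 reaction, the neutral 6β- and 9α-hydroxyls being far poorer nucleophiles, so no stereocentre is touched.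

**Step 2**
Reactants: 4 allyl marrubiinate
Product: 5 allyl 6-oxomarrubiinate
Conditions: Dess–Martin periodinane, CH2Cl2, 0 °C → rt
Reagents that add atoms: none
Why: Dess–Martin oxidation converts the axial secondary 6β-alcohol into the ketone while the tertiary 9α-alcohol, the furan and the allyl ester are inert, and C5 keeps the trans ring fusion, which is the stable arrangement.

**Step 3**
Reactants: 5 allyl 6-oxomarrubiinate
Product: 6 6-oxomarrubiinic acid
Conditions: Pd(PPh3)4 (5 mol %), morpholine, THF, rt
Reagents that add atoms: none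
Why: Tsuji–Trost deallylation, in which zerovalent palladium ionises the allyl ester and morpholine takes up the allyl group, frees the hindered acid without any hydrolytic step.

**Step 4**
Reactants: 6 6-oxomarrubiinic acid; 7 diphenylphosphoryl azide
Product: 8 6-oxomarrubiinoyl azide
Conditions: 7, Et3N, DMF, 0 °C → rt (kept below 25 °C)
Reagents that add atoms: none
Why: Acyl azide formation through the mixed carboxylic–phosphoric anhydride, in which the open-chain triethylammonium carboxylate attacks phosphorus and azide then displaces diphenyl phosphate at the acyl carbon, run cold so that the thermal Curtius rearrangement does not begin.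

**Step 5**
Reactants: 8 6-oxomarrubiinoyl azide
Product: 10 keto lactam (6-oxo 19,20-lactam), via C19 acyl nitrene 9 (not isolated)
Conditions: hν (254 nm, low-pressure mercury lamp, quartz), CH2Cl2 (0.005 M, degassed), 0 °C
Reagents that add atoms: none
Why: Excitation of the acyl azide expels N2 and gives the singlet acyl nitrene 9, which inserts in a single step into a C–H bond of the C20 methyl group and so forms the N–C20 bond. The closest known reaction is the photolytic intramolecular C–H insertion of C19 acyl azides of resin-acid-type diterpenoids, which gives the same bridged δ-lactams. The ring that closes is six-membered (N, C19, C4, C5, C10, C20), a 3-azabicyclo[3.3.1]nonan-2-one spanning ring A, and it closes through a cyclic insertion transition state that is available because C19 and C20 are both axial on the β face. No stereocentre is created, since the carbon attacked is a methyl group and C10 is not disturbed. The step needs site selectivity and chemoselectivity: the C6 carbonyl leaves no C–H bond for the competing γ-lactam, the axial C2–H bond could only give a strained 6-azabicyclo[3.2.1] γ-lactam, the 9α-hydroxyl lies on the opposite face, and high dilution keeps the nitrene away from the furan of a second molecule. The concerted photo-Curtius shift to the C4 isocyanate cannot be suppressed and its product is removed by chromatography.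

**Step 6**
Reactants: 10 keto lactam
Product: 13 16-acetoxybutenolide lactam, via furan endoperoxide 11 (not isolated), via 16-hydroxybutenolide 12 (not isolated)
Conditions: O2, hν (visible), 5,10,15,20-tetraphenylporphyrin (cat.), iPr2NEt, CH2Cl2, −78 °C; then Ac2O, DMAP (cat.), −78 → 0 °C
Reagents that add atoms: dioxygen, O=O; acetic anhydride, CC(=O)OC(C)=O
Why: Singlet oxygen adds across C15 and C16 of the furan in a [4+2] cycloaddition, the hindered amine removes the more accessible C15–H of the endoperoxide (Kornblum–DeLaMare fragmentation) so that the carbonyl ends at C15 and the hydroxyl at C16, and acetylation fixes the butenolide in its closed form, C16 arising as an inconsequential epimer mixture.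

**Step 7**
Reactants: 13 16-acetoxybutenolide lactam
Product: 14 spiro acetoxy lactone lactam
Conditions: DBU, toluene, rt → 50 °C
Reagents that add atoms: none
Why: Intramolecular oxa-Michael addition (5-exo-trig) of the 9α-hydroxyl to C13, the β-carbon of the closed butenolide and its only electrophilic alkene carbon while the acetate keeps the lactol from opening to a formyl acrylate; the addition is reversible and the two faces of C13 are flanked in a similar way by C1 and C17, so both C13 epimers are expected, the 13S isomer being separated and the 13R isomer returned to the same conditions.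

**Step 8**
Reactants: 14 spiro acetoxy lactone lactam
Product: 16 spiro lactol lactam, via lithium formyl carboxylate 15 (not isolated)
Conditions: LiOH, THF/H2O, 0 °C; then 1 M HCl to pH 3
Reagents that add atoms: none
Why: Saponification of the acylal acetate releases the formyl carboxylate, which cannot revert by retro-Michael reaction (the aldehyde has no α-hydrogen and the carboxylate does not acidify C14), and acidification closes it to the lactol with C13 untouched.

**Step 9**
Reactants: 16 spiro lactol lactam
Product: 17 spiro anhydride lactam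
Conditions: Dess–Martin periodinane, CH2Cl2, rt
Reagents that add atoms: none
Why: Dess–Martin oxidation of the lactol, a cyclic hemiacetal, gives the C16 carbonyl as a succinic anhydride under non-aqueous conditions in which the anhydride survives.

**Step 10**
Reactants: 17 spiro anhydride lactam
Product: 20 keto anhydride 19,20-lactone, via N-nitroso lactam 18 (not isolated), via cyclic diazo ester 19 (not isolated)
Conditions: N2O4, NaOAc, CH2Cl2, −20 → 0 °C; filter, evaporate cold; then toluene, 90 °C
Reagents that add atoms: dinitrogen tetroxide, O=[N+]([O-])[N+](=O)[O-]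
Why: N-Nitrosation of the secondary lactam followed by the thermal N-nitrosoamide rearrangement, in which the acyl group shifts from nitrogen to the nitroso oxygen and the diazo ester loses N2 while the tethered C19 carboxylate collapses onto C20 before this neopentyl-type centre can rearrange; C20 is not stereogenic, and the furan and the free hydroxyl, which would not tolerate N2O4, are no longer present.

**Step 11**
Reactants: 20 keto anhydride 19,20-lactone
Product: 22 target (13S)-9α,13-epoxy-6β-hydroxylabdane-19,20:16,15-diolide, via tripotassium hydroxy carboxylate 21 (not isolated)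
Conditions: KBH(sBu)3 (3.5 equiv), THF, −78 → −20 °C; then 1 M HCl, −78 °C → rt
Reagents that add atoms: none
Why: Hydride reduction with a bulky trialkylborohydride, which attacks the anhydride at C15, the carbonyl remote from the quaternary C13 (steric regiocontrol known for 2,2-disubstituted succinic anhydrides), and attacks the C6 ketone from the open α face because the β face is covered by the C19–O–C20 bridge, giving the axial 6β-alcohol, after which acid work-up closes the 15-hydroxy-16-acid to the γ-lactone.

**Compound list**

1 | marrubiin; 15,16-epoxy-9α-hydroxy-8βH-labda-13(16),14-dien-19,6β-olide (C19 β and C18 α on C4, 5α-H, 8α-methyl, 10β-methyl) | C[C@@H]1C[C@@H](O4)[C@@H]2[C@](C)(CCC[C@]2(C)C4=O)[C@@]1(O)CCc1ccoc1 | starting material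
2 | allyl bromide (3-bromoprop-1-ene) | C=CCBr | starting material
3 | potassium marrubiinate; potassium 15,16-epoxy-6β,9α-dihydroxylabda-13(16),14-dien-19-oate, ring centres as in 1 | C[C@@H]1C[C@@H](O)[C@@H]2[C@](C)(CCC[C@]2(C)C(=O)[O-])[C@@]1(O)CCc1ccoc1.[K+] | intermediate (not isolated)
4 | allyl marrubiinate; prop-2-enyl 15,16-epoxy-6β,9α-dihydroxylabda-13(16),14-dien-19-oate | C[C@@H]1C[C@@H](O)[C@@H]2[C@](C)(CCC[C@]2(C)C(=O)OCC=C)[C@@]1(O)CCc1ccoc1 | intermediate
5 | allyl 6-oxomarrubiinate; prop-2-enyl 15,16-epoxy-9α-hydroxy-6-oxolabda-13(16),14-dien-19-oate | C[C@@H]1CC(=O)[C@@H]2[C@](C)(CCC[C@]2(C)C(=O)OCC=C)[C@@]1(O)CCc1ccoc1 | intermediate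
6 | 6-oxomarrubiinic acid; 15,16-epoxy-9α-hydroxy-6-oxolabda-13(16),14-dien-19-oic acid | C[C@@H]1CC(=O)[C@@H]2[C@](C)(CCC[C@]2(C)C(=O)O)[C@@]1(O)CCc1ccoc1 | intermediate
7 | diphenylphosphoryl azide | [N-]=[N+]=NP(=O)(Oc1ccccc1)Oc1ccccc1 | starting material
8 | 6-oxomarrubiinoyl azide; 15,16-epoxy-9α-hydroxy-6-oxolabda-13(16),14-dien-19-oyl azide | C[C@@H]1CC(=O)[C@@H]2[C@](C)(CCC[C@]2(C)C(=O)N=[N+]=[N-])[C@@]1(O)CCc1ccoc1 | intermediate (key-step precursor)
9 | C19 acyl nitrene of 8 (monovalent nitrogen on the β-axial C19 carbonyl) | C[C@@H]1CC(=O)[C@@H]2[C@](C)(CCC[C@]2(C)C(=O)[N])[C@@]1(O)CCc1ccoc1 | intermediate (not isolated)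
10 | keto lactam; 15,16-epoxy-9α-hydroxy-6-oxolabda-13(16),14-dien-19,20-lactam (C19(=O)–NH–C20H2 bridge across the β face of ring A) | C[C@@H]1CC(=O)[C@@H]2[C@]3(CCC[C@]2(C)C(=O)NC3)[C@@]1(O)CCc1ccoc1 | intermediate (key-step product)
11 | furan endoperoxide; 15,16-epidioxy-15,16-epoxy-9α-hydroxy-6-oxolabd-13-en-19,20-lactam (mixture at C15 and C16) | C[C@@H]1CC(=O)[C@@H]2[C@]3(CCC[C@]2(C)C(=O)NC3)[C@@]1(O)CCC1=CC2OOC1O2 | intermediate (not isolated)
12 | 16-hydroxybutenolide; 9α,16-dihydroxy-6-oxolabd-13-en-15,16-olide 19,20-lactam (C16 epimers, present as its ammonium salt) | C[C@@H]1CC(=O)[C@@H]2[C@]3(CCC[C@]2(C)C(=O)NC3)[C@@]1(O)CCC1=CC(=O)OC1O | intermediate (not isolated)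
13 | 16-acetoxybutenolide lactam; 16-acetoxy-9α-hydroxy-6-oxolabd-13-en-15,16-olide 19,20-lactam (C16 epimers) | C[C@@H]1CC(=O)[C@@H]2[C@]3(CCC[C@]2(C)C(=O)NC3)[C@@]1(O)CCC1=CC(=O)OC1OC(C)=O | intermediate
14 | spiro acetoxy lactone lactam; (13S)-16-acetoxy-9α,13-epoxy-6-oxolabdan-15,16-olide 19,20-lactam (C16 epimers) | C[C@@H]1CC(=O)[C@@H]2[C@]3(CCC[C@]2(C)C(=O)NC3)[C@@]12CC[C@@]1(CC(=O)OC1OC(C)=O)O2 | intermediate
15 | lithium formyl carboxylate; lithium (13S)-9α,13-epoxy-6,16-dioxolabdan-15-oate 19,20-lactam | C[C@@H]1CC(=O)[C@@H]2[C@]3(CCC[C@]2(C)C(=O)NC3)[C@@]12CC[C@@](C=O)(CC(=O)[O-])O2.[Li+] | intermediate (not isolated)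
16 | spiro lactol lactam; (13S)-9α,13-epoxy-16-hydroxy-6-oxolabdan-15,16-olide 19,20-lactam (C16 epimers) | C[C@@H]1CC(=O)[C@@H]2[C@]3(CCC[C@]2(C)C(=O)NC3)[C@@]12CC[C@@]1(CC(=O)OC1O)O2 | intermediate
17 | spiro anhydride lactam; (13S)-9α,13-epoxy-6-oxolabdane-15,16-dioic anhydride 19,20-lactam | C[C@@H]1CC(=O)[C@@H]2[C@]3(CCC[C@]2(C)C(=O)NC3)[C@@]12CC[C@@]1(CC(=O)OC1=O)O2 | intermediate
18 | N-nitroso lactam; N-nitroso derivative of 17 | C[C@@H]1CC(=O)[C@@H]2[C@]3(CCC[C@]2(C)C(=O)N(N=O)C3)[C@@]12CC[C@@]1(CC(=O)OC1=O)O2 | intermediate (not isolated)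
19 | cyclic diazo ester; C19(=O)–O–N=N–C20 bridge (Z) on the skeleton of 17 | C[C@@H]1CC(=O)[C@@H]2[C@]3(CCC[C@]2(C)C(=O)O/N=N\C3)[C@@]12CC[C@@]1(CC(=O)OC1=O)O2 | intermediate (not isolated)
20 | keto anhydride 19,20-lactone; (13S)-9α,13-epoxy-6-oxolabdan-19,20-olide-15,16-dioic anhydride | C[C@@H]1CC(=O)[C@@H]2[C@]3(CCC[C@]2(C)C(=O)OC3)[C@@]12CC[C@@]1(CC(=O)OC1=O)O2 | intermediate
21 | tripotassium hydroxy carboxylate; tripotassium (13S)-9α,13-epoxy-6β,15-dioxidolabdan-19,20-olid-16-oate | C[C@@H]1C[C@@H]([O-])[C@@H]2[C@]3(CCC[C@]2(C)C(=O)OC3)[C@@]12CC[C@@](C(=O)[O-])(CC[O-])O2.[K+].[K+].[K+] | intermediate (not isolated)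
22 | (13S)-9α,13-epoxy-6β-hydroxylabdane-19,20:16,15-diolide (4α-methyl, 5α-H, 8α-methyl, 8β-H) | C[C@@H]1C[C@@H](O)[C@@H]2[C@]3(CCC[C@]2(C)C(=O)OC3)[C@@]12CC[C@@]1(CCOC1=O)O2 | target

**Step count and risks**

Total steps: 11. Longest linear sequence: 11 steps (1 → 22); the route is fully linear.

The three steps most likely to fail:

1. Step 5 (acyl nitrene insertion).
   - What may go wrong: the excited azide may lose N2 with a concerted 1,2-shift (photo-Curtius) and never form the free nitrene. Light may also be absorbed by the C6 ketone (Norrish α-cleavage) or by the furan, and the nitrene may be intercepted by the furan of another molecule.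
   - Fallback: it sets out from 4 and comes back at 10, and reaches C20 from the 6β-oxygen with radical chemistry. Compound 4 is treated with nitrosyl chloride (NOCl) and pyridine at −20 °C to give the 6β-nitrite ester F1. Barton nitrite photolysis (mercury lamp, Pyrex, benzene) generates the 6β-alkoxyl radical, which abstracts hydrogen from the syn-axial C20 methyl through a six-membered transition state; recombination with NO and tautomerisation should give the C20 oxime F2. Reduction with Zn in AcOH gives the C20 amino ester F3, which closes onto the neighbouring C19 allyl ester on warming to give the 6β-hydroxy lactam F4. Dess–Martin oxidation of the 6β-alcohol then delivers 10.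

2. Step 7 (oxa-Michael spirocyclisation).
   - What may go wrong: addition of a hindered tertiary alcohol to a fully substituted β-carbon may be slow. The base may strip the acetate so that the butenolide opens to a formyl acrylate, which would be attacked at C14. The two faces of C13 may be poorly distinguished.
   - Fallback: it sets out from 10 and comes back at 17, and activates C13 through an aldehyde instead of a lactone. Oxidation of the furan of 10 with dimethyldioxirane in acetone at −20 °C gives the cis-enedial F5, in which C13 is the β-carbon of the C15 enal. The 9α-hydroxyl adds to it in a 5-exo closure (catalytic Et3N) to give the spiro dialdehyde F6. Pinnick oxidation (NaClO2, NaH2PO4, 2-methyl-2-butene, tBuOH/H2O) gives the spiro diacid F7, and warming in Ac2O closes it to anhydride 17; the C13 epimers are separated at that stage.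

3. Step 11 (double reduction).
   - What may go wrong: hydride may be delivered to the wrong anhydride carbonyl (C16, activated by the α-oxygen). The 19,20-lactone acyl group may migrate to the newly formed 6β-alkoxide (translactonisation to the 19,6β-lactone). The C6 ketone may be reduced incompletely at low temperature.
   - Fallback: it sets out from 20 and comes back at 22, and separates the regiochemical choice from the hydride step. Opening of anhydride 20 with ethanethiol, Et3N and catalytic DMAP at the less hindered C15 carbonyl gives the S-ethyl 15-thioester 16-acid F8, whose constitution can be checked before any reduction. Fukuyama reduction (Et3SiH, palladium on carbon, acetone, rt) converts the thioester into the C15 aldehyde, which rests as the 15-hydroxy lactone F9. Luche-type reduction (NaBH4, CeCl3·7H2O, MeOH, −40 °C), in a protic medium where no free alkoxide persists, reduces the aldehyde and the C6 ketone from the α face, and mild acid closes the γ-lactone to give 22.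

**Further compounds**

F1 | step 5 | allyl 15,16-epoxy-9α-hydroxy-6β-nitrosooxylabda-13(16),14-dien-19-oate (6β-nitrite ester) | C[C@@H]1C[C@@H](ON=O)[C@@H]2[C@](C)(CCC[C@]2(C)C(=O)OCC=C)[C@@]1(O)CCc1ccoc1
F2 | step 5 | allyl 15,16-epoxy-6β,9α-dihydroxy-20-(hydroxyimino)labda-13(16),14-dien-19-oate (C20 oxime) | C[C@@H]1C[C@@H](O)[C@@H]2[C@](C=NO)(CCC[C@]2(C)C(=O)OCC=C)[C@@]1(O)CCc1ccoc1
F3 | step 5 | allyl 20-amino-15,16-epoxy-6β,9α-dihydroxylabda-13(16),14-dien-19-oate (C20 amino ester) | C[C@@H]1C[C@@H](O)[C@@H]2[C@](CN)(CCC[C@]2(C)C(=O)OCC=C)[C@@]1(O)CCc1ccoc1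
F4 | step 5 | 15,16-epoxy-6β,9α-dihydroxylabda-13(16),14-dien-19,20-lactam (6β-hydroxy lactam) | C[C@@H]1C[C@@H](O)[C@@H]2[C@]3(CCC[C@]2(C)C(=O)NC3)[C@@]1(O)CCc1ccoc1
F5 | step 7 | (13Z)-9α-hydroxy-6,15,16-trioxolabd-13-en-19,20-lactam (cis-enedial) | C[C@@H]1CC(=O)[C@@H]2[C@]3(CCC[C@]2(C)C(=O)NC3)[C@@]1(O)CC/C(C=O)=C/C=O
F6 | step 7 | (13S)-9α,13-epoxy-6,15,16-trioxolabdan-19,20-lactam (spiro dialdehyde) | C[C@@H]1CC(=O)[C@@H]2[C@]3(CCC[C@]2(C)C(=O)NC3)[C@@]12CC[C@@](C=O)(CC=O)O2
F7 | step 7 | (13S)-9α,13-epoxy-6-oxolabdane-15,16-dioic acid 19,20-lactam (spiro diacid) | C[C@@H]1CC(=O)[C@@H]2[C@]3(CCC[C@]2(C)C(=O)NC3)[C@@]12CC[C@@](C(=O)O)(CC(=O)O)O2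
F8 | step 11 | (13S)-9α,13-epoxy-15-(ethylsulfanyl)-6,15-dioxolabdan-19,20-olid-16-oic acid (S-ethyl 15-thioester 16-acid) | C[C@@H]1CC(=O)[C@@H]2[C@]3(CCC[C@]2(C)C(=O)OC3)[C@@]12CC[C@@](C(=O)O)(CC(=O)SCC)O2
F9 | step 11 | (13S)-9α,13-epoxy-15-hydroxy-6-oxolabdane-19,20:16,15-diolide (15-hydroxy lactone, C15 epimers) | C[C@@H]1CC(=O)[C@@H]2[C@]3(CCC[C@]2(C)C(=O)OC3)[C@@]12CC[C@@]1(CC(O)OC1=O)O2
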